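## Retrosynthetic overview

- The oxane ring is cut at O1–C6 and at C2–C3. This gives a C13 methyl ketone that already carries the finished bromocyclohexanol (ring A, as its silyl ether) and a geraniol-derived C7 unit that is an α-bromo carbanion at one end and an allylic carbonate at the other. Both bonds are made in one flask, as a formal [4+2] annulation of a ketone with a 1,4-dipole equivalent.
- Enabling feature: in the oxane, C6 carries the vinyl group, so O1–C6 is an allylic C–O bond (π-allyl retron). C2 is a tertiary ether carbon bonded to the CHBr carbon C3, so C2–C3 is the bond of a β-bromo alkoxide (ketone plus α-bromo carbanion retron). C3–C4–C5–C6 form one isoprenoid chain.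
- Ring A is built first from homoprenyl bromide and glutaric anhydride: an enol-lactone-terminated enantioselective bromonium cyclisation sets C–Br, then a double methyl addition gives the axial tertiary alcohol and the methyl ketone.
- Order of ring formation: cyclohexane (step 3), then oxane (step 12); the last step frees the tertiary alcohol.

Key step: step 12

Remark (assumption): the sense of induction of the thiophosphoramide (step 3) is assigned by analogy with the closest reported substrates; if this sense proves reversed, the enantiomeric catalyst is used. The tartrate (step 10) and Trost ligand (step 12) enantiomers are the ones that lead to the configurations drawn in 16 and 19.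

## Route

Step 1
Reactants: 1 5-bromo-2-methylpent-2-ene; 2 glutaric anhydride (oxane-2,6-dione)
Product: 3 9-methyl-5-oxodec-8-enoic acid
Conditions: Mg, THF, 23 °C; then added to 2 (1.5 equiv), THF, −78 → 0 °C; aq. HCl
Reagents that add atoms: none
Why: Acylation of a Grignard reagent by a cyclic anhydride at low temperature should stop at the keto acid, because the magnesium carboxylate formed is a poor electrophile; no stereocentre is formed.

Step 2
Reactants: 3 9-methyl-5-oxodec-8-enoic acid
Product: 4 6-(4-methylpent-3-en-1-yl)-3,4-dihydro-2H-pyran-2-one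
Conditions: (COCl)2, DMF (cat.), CH2Cl2, 0 °C; then Et3N, 0 → 23 °C
Reagents that add atoms: none
Why: Enol lactonisation of a δ-keto acid through its acid chloride and base-induced elimination should place the enol double bond inside the six-membered lactone, which fixes the nucleophilic carbon for step 3; no stereocentre is formed.

Step 3
Reactants: 4 6-(4-methylpent-3-en-1-yl)-3,4-dihydro-2H-pyran-2-one
Product: 6 3-[(1R,3R)-3-bromo-2,2-dimethyl-6-oxocyclohexyl]propanoic acid, via bicyclic bromo enol lactone 5 (not isolated)
Conditions: DBDMH (0.55 equiv), (S)-BINOL-derived N-triflyl thiophosphoramide (10 mol %), toluene/CH2Cl2, −90 °C; then LiOH, THF/H2O, 0 °C; aq. HCl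
Reagents that add atoms: 1,3-dibromo-5,5-dimethylhydantoin CC1(C)N(Br)C(=O)N(Br)C1=O; lithium hydroxide [Li+].[OH-]
Why: Proposed new method: the chiral Lewis base–bromenium complex should brominate the electron-rich trisubstituted alkene enantioselectively, and the bromonium ion is opened at its tertiary carbon by the enol lactone carbon in a chair-like 6-endo cation–olefin cyclisation whose acyloxy carbenium ion ends as ring ketone plus carboxylic acid after hydrolysis (closest known reactions: thiophosphoramide/DBDMH-catalysed enantioselective bromocyclisation of homogeranylarenes and enol-ester-terminated cation–olefin cyclisations); the C–Br centre is set by the catalyst, and the epimerisable α-centre of the ketone settles with the side chain equatorial, cis to bromine.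

Step 4
Reactants: 6 3-[(1R,3R)-3-bromo-2,2-dimethyl-6-oxocyclohexyl]propanoic acid
Product: 7 3-[(1R,3R)-3-bromo-2,2-dimethyl-6-oxocyclohexyl]-N-methoxy-N-methylpropanamide
Conditions: CDI, CH2Cl2, 23 °C; then MeNH(OMe)·HCl
Reagents that add atoms: N,O-dimethylhydroxylamine hydrochloride CNOC.Cl
Why: Weinreb amide formation through the acyl imidazolide should tolerate the ketone and the secondary bromide; no stereocentre is formed, and the α-centre stays in its favoured equatorial form.

Step 5
Reactants: 7 3-[(1R,3R)-3-bromo-2,2-dimethyl-6-oxocyclohexyl]-N-methoxy-N-methylpropanamide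
Product: 9 4-[(1R,3R,6S)-3-bromo-2,2,6-trimethyl-6-(trimethylsilyloxy)cyclohexyl]butan-2-one, via bis(bromomagnesium) adduct 8 (not isolated)
Conditions: MeMgBr (3.5 equiv), LaCl3·2LiCl (1 equiv), THF, −78 → 0 °C; then TMSOTf, −78 → 0 °C; aq. NaHCO3
Reagents that add atoms: methylmagnesium bromide C[Mg]Br; trimethylsilyl trifluoromethanesulfonate C[Si](C)(C)OS(=O)(=O)C(F)(F)F
Why: In this Grignard addition the Weinreb amide should stop at the chelated tetrahedral adduct (methyl ketone after work-up), while the ring ketone is attacked on its equatorial face because the axial methyl of the gem-dimethyl group blocks the axial path, giving the axial tertiary alkoxide cis to the side chain; it is silylated in the flask so that the free hydroxy ketone, which would close to a hemiketal, is never handled.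

Step 6
Reactants: 10 geraniol, (2E)-3,7-dimethylocta-2,6-dien-1-ol
Product: 11 tert-butyl (2E)-3,7-dimethylocta-2,6-dien-1-yl carbonate
Conditions: Boc2O, DMAP (cat.), MeCN, 23 °C
Reagents that add atoms: di-tert-butyl dicarbonate CC(C)(C)OC(=O)OC(=O)OC(C)(C)C
Why: DMAP-catalysed O-acylation should turn the allylic alcohol into a hindered tert-butyl carbonate, a leaving group for π-allylpalladium formation that resists Grignard reagents at −78 °C; no stereocentre is formed.

Step 7
Reactants: 11 tert-butyl (2E)-3,7-dimethylocta-2,6-dien-1-yl carbonate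
Product: 12 tert-butyl (2E)-3-methyl-6-oxohex-2-en-1-yl carbonate
Conditions: O3 (1 equiv), pyridine, CH2Cl2, −78 °C; then Me2S
Reagents that add atoms: ozone [O-][O+]=O
Why: In this ozonolysis the distal trisubstituted alkene is more electron-rich than the alkene deactivated by the allylic carbonate, so one equivalent of ozone should cleave it selectively; no stereocentre is formed.

Step 8
Reactants: 12 tert-butyl (2E)-3-methyl-6-oxohex-2-en-1-yl carbonate
Product: 13 tert-butyl (2E)-6-hydroxy-3-methylhex-2-en-1-yl carbonate
Conditions: NaBH4, MeOH, 0 °C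
Reagents that add atoms: none
Why: Borohydride reduction of the aldehyde should leave carbonate and alkene untouched; no stereocentre is formed.

Step 9
Reactants: 13 tert-butyl (2E)-6-hydroxy-3-methylhex-2-en-1-yl carbonate
Product: 14 tert-butyl (2E)-3-methyl-6-[(4-methylphenyl)sulfanyl]hex-2-en-1-yl carbonate
Conditions: (4-MeC6H4S)2, PBu3, pyridine, 23 °C
Reagents that add atoms: bis(4-methylphenyl) disulfide Cc1ccc(SSc2ccc(C)cc2)cc1
Why: Hata thioetherification (disulfide/trialkylphosphine) should replace the primary hydroxyl by the arylthio group through SN2 displacement of the phosphonium-activated oxygen; no stereocentre is formed.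

Step 10
Reactants: 14 tert-butyl (2E)-3-methyl-6-[(4-methylphenyl)sulfanyl]hex-2-en-1-yl carbonate
Product: 15 tert-butyl (2E)-3-methyl-6-[(4-methylphenyl)sulfinyl]hex-2-en-1-yl carbonate
Conditions: Ti(OiPr)4, diethyl tartrate (whichever enantiomer leads on to the 6R bromide 16), H2O, cumene hydroperoxide, CH2Cl2, −20 °C
Reagents that add atoms: cumene hydroperoxide CC(C)(OO)c1ccccc1
Why: Kagan sulfoxidation should transfer oxygen enantioselectively to the aryl alkyl sulfide (the titanium reagent epoxidises only allylic alcohols, so the alkene is safe), setting the sulfur stereocentre that serves as a handle for the next two steps.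

Step 11
Reactants: 15 tert-butyl (2E)-3-methyl-6-[(4-methylphenyl)sulfinyl]hex-2-en-1-yl carbonate
Product: 16 tert-butyl (2E,6R)-6-bromo-3-methyl-6-[(4-methylphenyl)sulfinyl]hex-2-en-1-yl carbonate
Conditions: NBS, pyridine, CH2Cl2/MeCN, −20 °C; separation of the (6R) diastereomer
Reagents that add atoms: N-bromosuccinimide O=C1CCC(=O)N1Br
Why: α-Halogenation of the sulfoxide through a bromosulfoxonium ylide should place bromine on the sulfinyl-bearing carbon under control of the sulfur stereocentre (15 being the enantiomer that favours 6R), and the purified (6R) diastereomer fixes the configuration of the future CHBr carbon.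

Step 12
Reactants: 9 4-[(1R,3R,6S)-3-bromo-2,2,6-trimethyl-6-(trimethylsilyloxy)cyclohexyl]butan-2-one; 16 tert-butyl (2E,6R)-6-bromo-3-methyl-6-[(4-methylphenyl)sulfinyl]hex-2-en-1-yl carbonate
Product: 19 {[(1S,2R,4R)-4-bromo-2-{2-[(2S,3R,6S)-3-bromo-6-ethenyl-2,6-dimethyloxan-2-yl]ethyl}-1,3,3-trimethylcyclohexyl]oxy}(trimethyl)silane, via α-bromoalkyl Grignard reagent 17 (not isolated), via β-bromo magnesium alkoxide 18 (not isolated)
Conditions: 16, EtMgCl (1.0 equiv), THF, −78 °C, 10 min; 9, −78 → −50 °C; then ZnCl2 (1.0 equiv), Pd2(dba)3·CHCl3 (2.5 mol %), DACH-phenyl Trost ligand (7.5 mol %, enantiomer giving 19), −50 → 23 °C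
Reagents that add atoms: none
Why: Proposed new method: ethylmagnesium chloride attacks sulfur of 16 (sulfoxide–magnesium exchange) and releases the α-bromoalkyl Grignard reagent 17 with retention at carbon, 17 adds to the methyl ketone of 9 to form the oxane C2–C3 bond as the β-bromo magnesium alkoxide 18, and after transmetalation to zinc the alkoxide is allylated by the π-allylpalladium complex ionised from the tert-butyl carbonate to form the O1–C6 bond; the closest known reactions are carbonyl additions of configurationally stable α-haloalkyl Grignard reagents made by sulfoxide–magnesium exchange and the palladium-catalysed allylic etherification of zinc alkoxides, here merged into a formal [4+2] annulation. The oxane closes by 6-exo attack of the alkoxide oxygen on the more substituted terminus of the π-allyl unit, the eight-membered alternative at the primary terminus being disfavoured by ring size. Oxane C3 (CHBr) is set by the configuration of the carbenoid carbon, transferred with retention, and oxane C6 (methyl, vinyl) by the Trost ligand, which selects the face of the π-allyl unit presented to the tethered oxygen. Oxane C2 is set by the face of the ketone that is attacked, and because methyl and the CH2CH2 chain differ little no substrate bias is claimed, so the C2 epimer is expected as a co-product to be removed by chromatography at this stage. The step needs chemoselectivity for ketone addition over attack on the carbonate and for six-ring O-allylation over three-ring epoxide closure, which the low temperature, the hindered tert-butyl carbonate and the covalent magnesium or zinc alkoxide are meant to secure, while the silyl ether keeps the ring A oxygen silent.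

Step 13
Reactants: 19 {[(1S,2R,4R)-4-bromo-2-{2-[(2S,3R,6S)-3-bromo-6-ethenyl-2,6-dimethyloxan-2-yl]ethyl}-1,3,3-trimethylcyclohexyl]oxy}(trimethyl)silane
Product: 20 (1S,2R,4R)-4-bromo-2-{2-[(2S,3R,6S)-3-bromo-6-ethenyl-2,6-dimethyloxan-2-yl]ethyl}-1,3,3-trimethylcyclohexan-1-ol
Conditions: K2CO3 (cat.), MeOH, 23 °C
Reagents that add atoms: none
Why: Base-catalysed methanolysis of the tertiary trimethylsilyl ether should free the axial tertiary alcohol without touching the secondary bromides, the tertiary allylic ether or any stereocentre.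

## Compound list

1 | 5-bromo-2-methylpent-2-ene | CC(C)=CCCBr | starting material
2 | glutaric anhydride (oxane-2,6-dione) | O=C1CCCC(=O)O1 | starting material
3 | 9-methyl-5-oxodec-8-enoic acid | CC(C)=CCCC(=O)CCCC(=O)O | intermediate
4 | 6-(4-methylpent-3-en-1-yl)-3,4-dihydro-2H-pyran-2-one | CC(C)=CCCC1=CCCC(=O)O1 | intermediate
5 | (4aR,6R)-6-bromo-5,5-dimethyl-3,4,4a,5,6,7-hexahydro-2H-chromen-2-one (bicyclic bromo enol lactone, not isolated) | O=C1CC[C@@H]2C(C)(C)[C@H](Br)CC=C2O1 | intermediate
6 | 3-[(1R,3R)-3-bromo-2,2-dimethyl-6-oxocyclohexyl]propanoic acid | OC(=O)CC[C@@H]1C(C)(C)[C@H](Br)CCC1=O | intermediate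
7 | 3-[(1R,3R)-3-bromo-2,2-dimethyl-6-oxocyclohexyl]-N-methoxy-N-methylpropanamide | CON(C)C(=O)CC[C@@H]1C(C)(C)[C@H](Br)CCC1=O | intermediate
8 | bis(bromomagnesium) adduct: ring tertiary alkoxide plus Weinreb tetrahedral alkoxide (not isolated) | CON(C)C(C)(O[Mg]Br)CC[C@@H]1C(C)(C)[C@H](Br)CC[C@]1(C)O[Mg]Br | intermediate
9 | 4-[(1R,3R,6S)-3-bromo-2,2,6-trimethyl-6-(trimethylsilyloxy)cyclohexyl]butan-2-one | CC(=O)CC[C@@H]1C(C)(C)[C@H](Br)CC[C@]1(C)O[Si](C)(C)C | intermediate
10 | geraniol, (2E)-3,7-dimethylocta-2,6-dien-1-ol | CC(C)=CCC/C(C)=C/CO | starting material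
11 | tert-butyl (2E)-3,7-dimethylocta-2,6-dien-1-yl carbonate | CC(C)=CCC/C(C)=C/COC(=O)OC(C)(C)C | intermediate
12 | tert-butyl (2E)-3-methyl-6-oxohex-2-en-1-yl carbonate | O=CCC/C(C)=C/COC(=O)OC(C)(C)C | intermediate
13 | tert-butyl (2E)-6-hydroxy-3-methylhex-2-en-1-yl carbonate | OCCC/C(C)=C/COC(=O)OC(C)(C)C | intermediate
14 | tert-butyl (2E)-3-methyl-6-[(4-methylphenyl)sulfanyl]hex-2-en-1-yl carbonate | Cc1ccc(SCCC/C(C)=C/COC(=O)OC(C)(C)C)cc1 | intermediate
15 | tert-butyl (2E)-3-methyl-6-[(4-methylphenyl)sulfinyl]hex-2-en-1-yl carbonate (one enantiomer; hand of the sulfinyl group not drawn here or in 16) | Cc1ccc(cc1)S(=O)CCC/C(C)=C/COC(=O)OC(C)(C)C | intermediate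
16 | tert-butyl (2E,6R)-6-bromo-3-methyl-6-[(4-methylphenyl)sulfinyl]hex-2-en-1-yl carbonate | Cc1ccc(cc1)S(=O)[C@H](Br)CC/C(C)=C/COC(=O)OC(C)(C)C | intermediate
17 | tert-butyl (2E,6R)-6-bromo-6-(chloromagnesio)-3-methylhex-2-en-1-yl carbonate (α-bromoalkyl Grignard reagent, not isolated) | Cl[Mg][C@H](Br)CC/C(C)=C/COC(=O)OC(C)(C)C | intermediate
18 | tert-butyl (2E,6R,7S)-6-bromo-7-(chloromagnesiooxy)-3,7-dimethyl-9-[(1R,3R,6S)-3-bromo-2,2,6-trimethyl-6-(trimethylsilyloxy)cyclohexyl]non-2-en-1-yl carbonate (not isolated) | CC(C)(C)OC(=O)OC/C=C(C)/CC[C@@H](Br)[C@](C)(CC[C@@H]1C(C)(C)[C@H](Br)CC[C@]1(C)O[Si](C)(C)C)O[Mg]Cl | intermediate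
19 | {[(1S,2R,4R)-4-bromo-2-{2-[(2S,3R,6S)-3-bromo-6-ethenyl-2,6-dimethyloxan-2-yl]ethyl}-1,3,3-trimethylcyclohexyl]oxy}(trimethyl)silane | C=C[C@]1(C)CC[C@@H](Br)[C@](C)(CC[C@@H]2C(C)(C)[C@H](Br)CC[C@]2(C)O[Si](C)(C)C)O1 | intermediate
20 | (1S,2R,4R)-4-bromo-2-{2-[(2S,3R,6S)-3-bromo-6-ethenyl-2,6-dimethyloxan-2-yl]ethyl}-1,3,3-trimethylcyclohexan-1-ol | C=C[C@]1(C)CC[C@@H](Br)[C@](C)(CC[C@@H]2C(C)(C)[C@H](Br)CC[C@]2(C)O)O1 | target

## Summary and risk

Total step count: 13. Longest linear sequence: 8 steps (steps 6 to 13, from geraniol).

Steps most likely to fail: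

1. Step 12 (Proposed new method). Facial discrimination at the methyl ketone is expected to be weak, so the C2-oxane epimer should form alongside the product. In addition, the carbenoid may racemise or suffer bromine–magnesium exchange instead of sulfoxide–magnesium exchange, the ketone may be enolised, and the β-bromo alkoxide may close prematurely to an epoxide. Fallback with known reactions, setting out from 9 and 16 and coming back at 19: the Grignard reagent 17 is generated and added to 9 as before, but the mixture is warmed to 23 °C without palladium, so that the alkoxide 18 deliberately closes (Köbrich-type carbenoid epoxidation of a ketone) to the trisubstituted epoxide tert-butyl (2E)-5-[(2S,3S)-3-{2-[(1R,3R,6S)-3-bromo-2,2,6-trimethyl-6-(trimethylsilyloxy)cyclohexyl]ethyl}-3-methyloxiran-2-yl]-3-methylpent-2-en-1-yl carbonate F1. This stable epoxide is separated from its geometric isomer. It is then opened with Li2NiBr4 in THF at the less substituted carbon with inversion to the bromohydrin tert-butyl (2E,6R,7S)-6-bromo-7-hydroxy-3,7-dimethyl-9-[(1R,3R,6S)-3-bromo-2,2,6-trimethyl-6-(trimethylsilyloxy)cyclohexyl]non-2-en-1-yl carbonate F2. F2 is cyclised as its zinc alkoxide (Et2Zn) with Pd2(dba)3·CHCl3 and the appropriate Trost ligand enantiomer to 19.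

2. Step 3 (Proposed new method). Enantio-induction may be insufficient with an enol lactone as terminating nucleophile, and the enol lactone double bond may be brominated in competition. Fallback with known reactions, setting out from 4 and coming back at 6: racemic bromonium cyclisation with Et2SBr·SbCl5Br in MeNO2 at −25 °C and the same hydrolytic work-up should give racemic 3-(3-bromo-2,2-dimethyl-6-oxocyclohexyl)propanoic acid F3. Classical resolution follows by crystallisation of the salt with 1-phenylethylamine (whichever enantiomer crystallises with 6), 1-phenylethanaminium 3-[(1R,3R)-3-bromo-2,2-dimethyl-6-oxocyclohexyl]propanoate F4, and acidification of F4 returns 6.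

3. Step 11. Diastereoselectivity in the α-bromination may be low, the trisubstituted alkene may be brominated, and the sulfur centre may be scrambled. Fallback, setting out from 12 and coming back at 19: the aldehyde is converted with (PhO)3P, Br2 and Et3N into the geminal dibromide tert-butyl (2E)-6,6-dibromo-3-methylhex-2-en-1-yl carbonate F5. Bromine–magnesium exchange with iPrMgCl·LiCl at −78 °C gives the racemic carbenoid tert-butyl (2E)-6-bromo-6-(chloromagnesio)-3-methylhex-2-en-1-yl carbonate F6. F6 is combined with 9 under the conditions of step 12 to give 19, with the price that the C3 epimers of the oxane must also be separated.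

Further compounds
F1 | step 12 | tert-butyl (2E)-5-[(2S,3S)-3-{2-[(1R,3R,6S)-3-bromo-2,2,6-trimethyl-6-(trimethylsilyloxy)cyclohexyl]ethyl}-3-methyloxiran-2-yl]-3-methylpent-2-en-1-yl carbonate | CC(C)(C)OC(=O)OC/C=C(C)/CC[C@@H]1O[C@@]1(C)CC[C@@H]2C(C)(C)[C@H](Br)CC[C@]2(C)O[Si](C)(C)C
F2 | step 12 | tert-butyl (2E,6R,7S)-6-bromo-7-hydroxy-3,7-dimethyl-9-[(1R,3R,6S)-3-bromo-2,2,6-trimethyl-6-(trimethylsilyloxy)cyclohexyl]non-2-en-1-yl carbonate | CC(C)(C)OC(=O)OC/C=C(C)/CC[C@@H](Br)[C@](C)(CC[C@@H]1C(C)(C)[C@H](Br)CC[C@]1(C)O[Si](C)(C)C)O
F3 | step 3 | racemic 3-(3-bromo-2,2-dimethyl-6-oxocyclohexyl)propanoic acid, (1R,3R) and (1S,3S) | OC(=O)CC[C@@H]1C(C)(C)[C@H](Br)CCC1=O.OC(=O)CC[C@H]1C(C)(C)[C@@H](Br)CCC1=O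
F4 | step 3 | 1-phenylethanaminium 3-[(1R,3R)-3-bromo-2,2-dimethyl-6-oxocyclohexyl]propanoate (hand of the amine not drawn) | CC([NH3+])c1ccccc1.[O-]C(=O)CC[C@@H]1C(C)(C)[C@H](Br)CCC1=O
F5 | step 11 | tert-butyl (2E)-6,6-dibromo-3-methylhex-2-en-1-yl carbonate | BrC(Br)CC/C(C)=C/COC(=O)OC(C)(C)C
F6 | step 11 | racemic tert-butyl (2E)-6-bromo-6-(chloromagnesio)-3-methylhex-2-en-1-yl carbonate | Cl[Mg]C(Br)CC/C(C)=C/COC(=O)OC(C)(C)C
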